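## Retrosynthetic overview

1. Target 35 ← desilylation, C14 oxidation and PMB removal from macrocycle 32. The ten-membered ring is closed last by ring-closing metathesis at C1=C10 of seco ester 31. (Germacrane numbering: lactone O on C6, ring fusion C6/C7, ester on C8, OH on C9, CHO = C14 on C10, CH2OH = C15 on C4.)
2. 31 ← acylation of alcohol 29 with (S)-2-methylbutanoic acid 30. 29 ← zinc Barbier union of bromomethyl butenolide 17 (fragment 1) with α-silyloxy aldehyde 27 (fragment 2), which sets C7 and C8 and creates the α-methylene lactone.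
3. 17 ← enal 7 + alkyne 10 by asymmetric alkynylation (sets C6), directed hydroalumination/iodination and carbonylative lactonisation. 7 ← but-2-yne-1,4-diol 1 by hydroalumination/iodination and Negishi coupling (fixes the C4=C5 geometry).
4. 27 ← 2-bromoallyl PMB ether 19 + glycerate Weinreb amide 21. A chelation-controlled reduction sets C9, and the glycerate carbon is then excised with periodate.
5. Ring order: butenolide (fragment 1) → α-methylene-γ-butyrolactone (coupling) → ten-membered carbocycle (metathesis).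

Assumption: (S,S)-ProPhenol is taken to give the (R)-carbinol in step 6; if the facial sense is the reverse, the (R,R)-ligand is used instead.

## Route

**Fragment 1 (bromomethyl butenolide 17)**

Step 1
Reactants: 1 but-2-yne-1,4-diol
Product: 2 4-[(tert-butyldimethylsilyl)oxy]but-2-yn-1-ol
Conditions: NaH (1 equiv), TBSCl (1 equiv), THF, 0 °C → rt, diol in threefold excess
Reagents that add atoms: tert-butyldimethylsilyl chloride, C[Si](C)(Cl)C(C)(C)C
Why: Statistical mono-O-silylation of the symmetrical diol through its monosodium alkoxide, the excess diol suppressing the bis-ether.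

Step 2
Reactants: 2 4-[(tert-butyldimethylsilyl)oxy]but-2-yn-1-ol
Product: 4 (2Z)-4-[(tert-butyldimethylsilyl)oxy]-3-iodobut-2-en-1-ol, via cyclic vinylalanate 3 (not isolated)
Conditions: NaAlH2(OCH2CH2OMe)2, THF, 0 °C → rt; then I2, THF, −78 → 0 °C
Reagents that add atoms: iodine, II
Why: Hydroxyl-directed trans-hydroalumination puts aluminium on the distal alkyne carbon cis to CH2OH, and iodinolysis with retention gives the (Z)-vinyl iodide.

Step 3
Reactants: 4 (2Z)-4-[(tert-butyldimethylsilyl)oxy]-3-iodobut-2-en-1-ol; 5 but-3-en-1-ylzinc bromide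
Product: 6 (2E)-3-{[(tert-butyldimethylsilyl)oxy]methyl}hepta-2,6-dien-1-ol
Conditions: Pd(dppf)Cl2 (5 mol %), THF, rt → 45 °C
Reagents that add atoms: none
Why: Negishi sp2–sp3 cross-coupling proceeds with retention, so the butenyl chain ends up cis to CH2OH, which is the ring-cis C4=C5 geometry of the target.

Step 4
Reactants: 6 (2E)-3-{[(tert-butyldimethylsilyl)oxy]methyl}hepta-2,6-dien-1-ol
Product: 7 (2E)-3-{[(tert-butyldimethylsilyl)oxy]methyl}hepta-2,6-dienal
Conditions: MnO2, CH2Cl2, rt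
Reagents that add atoms: none
Why: Neutral allylic oxidation with MnO2 gives the enal without isomerising the trisubstituted alkene or touching the silyl ether.

Step 5
Reactants: 8 3-bromoprop-1-yne (propargyl bromide); 9 4-methoxybenzyl alcohol
Product: 10 1-methoxy-4-[(prop-2-yn-1-yloxy)methyl]benzene
Conditions: NaH, THF, 0 °C → rt
Reagents that add atoms: none
Why: Williamson ether synthesis, SN2 attack of the benzylic alkoxide on the propargylic bromide.

Step 6
Reactants: 7 (2E)-3-{[(tert-butyldimethylsilyl)oxy]methyl}hepta-2,6-dienal; 10 1-methoxy-4-[(prop-2-yn-1-yloxy)methyl]benzene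
Product: 12 (4R,5E)-6-{[(tert-butyldimethylsilyl)oxy]methyl}-1-[(4-methoxyphenyl)methoxy]deca-5,9-dien-2-yn-4-ol, via alkynyl(methyl)zinc 11 (not isolated)
Conditions: Me2Zn, (S,S)-ProPhenol (20 mol %), Ph3PO (40 mol %), toluene, 0 → 4 °C
Reagents that add atoms: none
Why: Zinc–ProPhenol catalysed asymmetric alkynylation of an enal, in which the dinuclear zinc complex delivers the alkynyl group to one aldehyde face and so sets C6 as R.

Step 7
Reactants: 12 (4R,5E)-6-{[(tert-butyldimethylsilyl)oxy]methyl}-1-[(4-methoxyphenyl)methoxy]deca-5,9-dien-2-yn-4-ol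
Product: 14 (2Z,4R,5E)-6-{[(tert-butyldimethylsilyl)oxy]methyl}-2-iodo-1-[(4-methoxyphenyl)methoxy]deca-2,5,9-trien-4-ol, via cyclic vinylalanate 13 (not isolated)
Conditions: NaAlH2(OCH2CH2OMe)2, Et2O, 0 °C; then I2, −78 °C
Reagents that add atoms: iodine, II
Why: The C6 alkoxide directs a second trans-hydroalumination/iodination, giving the γ-iodo allylic alcohol with iodine cis to the carbinol carbon and leaving C6 untouched.

Step 8
Reactants: 14 (2Z,4R,5E)-6-{[(tert-butyldimethylsilyl)oxy]methyl}-2-iodo-1-[(4-methoxyphenyl)methoxy]deca-2,5,9-trien-4-ol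
Product: 15 (5R)-5-[(1E)-2-{[(tert-butyldimethylsilyl)oxy]methyl}hexa-1,5-dien-1-yl]-3-{[(4-methoxyphenyl)methoxy]methyl}furan-2(5H)-one
Conditions: PdCl2(PPh3)2 (5 mol %), CO (1 atm), i-Pr2NEt, THF, 40 °C
Reagents that add atoms: carbon monoxide, [C-]#[O+]
Why: Palladium-catalysed carbonylative lactonisation: oxidative addition of zerovalent palladium to the vinyl iodide, CO insertion and capture of the acylpalladium by the cis hydroxyl close the butenolide.

Step 9
Reactants: 15 (5R)-5-[(1E)-2-{[(tert-butyldimethylsilyl)oxy]methyl}hexa-1,5-dien-1-yl]-3-{[(4-methoxyphenyl)methoxy]methyl}furan-2(5H)-one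
Product: 16 (5R)-5-[(1E)-2-{[(tert-butyldimethylsilyl)oxy]methyl}hexa-1,5-dien-1-yl]-3-(hydroxymethyl)furan-2(5H)-one
Conditions: DDQ, CH2Cl2/pH 7 buffer, 0 °C
Reagents that add atoms: none
Why: Oxidative PMB ether cleavage by DDQ is selective for the electron-rich benzyl group and leaves the TBS ether and the alkenes alone.

Step 10
Reactants: 16 (5R)-5-[(1E)-2-{[(tert-butyldimethylsilyl)oxy]methyl}hexa-1,5-dien-1-yl]-3-(hydroxymethyl)furan-2(5H)-one
Product: 17 (5R)-3-(bromomethyl)-5-[(1E)-2-{[(tert-butyldimethylsilyl)oxy]methyl}hexa-1,5-dien-1-yl]furan-2(5H)-one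
Conditions: CBr4, PPh3, CH2Cl2, 0 °C
Reagents that add atoms: carbon tetrabromide, BrC(Br)(Br)Br
Why: Appel bromination (SN2 on the alkoxyphosphonium ion) runs under neutral conditions that spare the base-sensitive C6–H of the butenolide.

**Fragment 2 (aldehyde 27)**

Step 11
Reactants: 18 2,3-dibromoprop-1-ene; 9 4-methoxybenzyl alcohol
Product: 19 1-{[(2-bromoprop-2-en-1-yl)oxy]methyl}-4-methoxybenzene
Conditions: NaH, THF/DMF, 0 °C → rt
Reagents that add atoms: none
Why: Williamson etherification at the allylic bromide, the vinylic bromide being inert to SN2.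

Step 12
Reactants: 20 methyl (4R)-2,2-dimethyl-1,3-dioxolane-4-carboxylate
Product: 21 (4R)-N-methoxy-N,2,2-trimethyl-1,3-dioxolane-4-carboxamide
Conditions: MeNHOMe·HCl, i-PrMgCl, THF, −20 °C
Reagents that add atoms: N,O-dimethylhydroxylamine hydrochloride, CNOC.Cl
Why: Weinreb amide formation by aminolysis of the ester with the chloromagnesium amide at low temperature, which keeps the α-alkoxy stereocentre intact.

Step 13
Reactants: 19 1-{[(2-bromoprop-2-en-1-yl)oxy]methyl}-4-methoxybenzene; 21 (4R)-N-methoxy-N,2,2-trimethyl-1,3-dioxolane-4-carboxamide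
Product: 23 1-[(4R)-2,2-dimethyl-1,3-dioxolan-4-yl]-2-{[(4-methoxyphenyl)methoxy]methyl}prop-2-en-1-one, via 2-lithioallyl ether 22 (not isolated)
Conditions: t-BuLi (2 equiv), Et2O, −78 °C; then 21, −78 → −40 °C; inverse quench into cold aq. citric acid
Reagents that add atoms: none
Why: Bromine–lithium exchange followed by Weinreb ketone synthesis, the chelated tetrahedral intermediate preventing over-addition and the acidic inverse quench preventing amine conjugate addition to the enone.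

Step 14
Reactants: 23 1-[(4R)-2,2-dimethyl-1,3-dioxolan-4-yl]-2-{[(4-methoxyphenyl)methoxy]methyl}prop-2-en-1-one
Product: 24 (1S)-1-[(4R)-2,2-dimethyl-1,3-dioxolan-4-yl]-2-{[(4-methoxyphenyl)methoxy]methyl}prop-2-en-1-ol
Conditions: Zn(BH4)2, Et2O, −30 °C
Reagents that add atoms: none
Why: Chelation-controlled (Cram chelate) 1,2-reduction: zinc bridges the ketone and the α-dioxolane oxygen and hydride enters from the side of the α-hydrogen, giving the anti alcohol whose carbinol carbon is the future C9 (S).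

Step 15
Reactants: 24 (1S)-1-[(4R)-2,2-dimethyl-1,3-dioxolan-4-yl]-2-{[(4-methoxyphenyl)methoxy]methyl}prop-2-en-1-ol
Product: 25 tert-butyl{[(1S)-1-[(4R)-2,2-dimethyl-1,3-dioxolan-4-yl]-2-{[(4-methoxyphenyl)methoxy]methyl}prop-2-en-1-yl]oxy}dimethylsilane
Conditions: TBSOTf, 2,6-lutidine, CH2Cl2, −78 → 0 °C
Reagents that add atoms: tert-butyldimethylsilyl trifluoromethanesulfonate, C[Si](C)(OS(=O)(=O)C(F)(F)F)C(C)(C)C
Why: O-silylation of the hindered secondary allylic alcohol with the reactive silyl triflate and a non-nucleophilic base.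

Step 16
Reactants: 25 tert-butyl{[(1S)-1-[(4R)-2,2-dimethyl-1,3-dioxolan-4-yl]-2-{[(4-methoxyphenyl)methoxy]methyl}prop-2-en-1-yl]oxy}dimethylsilane
Product: 26 (2R,3S)-3-[(tert-butyldimethylsilyl)oxy]-4-{[(4-methoxyphenyl)methoxy]methyl}pent-4-ene-1,2-diol
Conditions: CuCl2·2H2O, MeCN, 0 °C
Reagents that add atoms: none
Why: Mild Lewis-acid hydrolysis of the terminal isopropylidene ketal, which is more labile than the secondary TBS ether and the PMB ether.

Step 17
Reactants: 26 (2R,3S)-3-[(tert-butyldimethylsilyl)oxy]-4-{[(4-methoxyphenyl)methoxy]methyl}pent-4-ene-1,2-diol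
Product: 27 (2S)-2-[(tert-butyldimethylsilyl)oxy]-3-{[(4-methoxyphenyl)methoxy]methyl}but-3-enal
Conditions: NaIO4 on wet silica gel, CH2Cl2, rt; used at once
Reagents that add atoms: none
Why: Periodate glycol cleavage (Malaprade) removes the glycerate carbon under neutral conditions, so the α-silyloxy β,γ-unsaturated aldehyde neither epimerises nor moves into conjugation.

**Union and end game**

Step 18
Reactants: 17 (5R)-3-(bromomethyl)-5-[(1E)-2-{[(tert-butyldimethylsilyl)oxy]methyl}hexa-1,5-dien-1-yl]furan-2(5H)-one; 27 (2S)-2-[(tert-butyldimethylsilyl)oxy]-3-{[(4-methoxyphenyl)methoxy]methyl}but-3-enal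
Product: 29 (4R,5R)-4-[(1R,2S)-2-[(tert-butyldimethylsilyl)oxy]-1-hydroxy-3-{[(4-methoxyphenyl)methoxy]methyl}but-3-en-1-yl]-5-[(1E)-2-{[(tert-butyldimethylsilyl)oxy]methyl}hexa-1,5-dien-1-yl]-3-methylideneoxolan-2-one, via allylzinc bromide 28 (not isolated)
Conditions: Zn dust, THF/sat. aq. NH4Cl, 0 °C → rt
Reagents that add atoms: none
Why: Zinc Barbier allylation in which the allylzinc reacts at its γ-carbon (SE2') through a chair Zimmerman–Traxler transition state: attack anti to the C6 substituent sets C7 (trans-lactone), the ring-fixed allyl geometry sets C8 relative to C7, and this coincides with Felkin–Anh attack on the α-silyloxy aldehyde (8,9-anti), so the two controls are matched.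

Step 19
Reactants: 29 (4R,5R)-4-[(1R,2S)-2-[(tert-butyldimethylsilyl)oxy]-1-hydroxy-3-{[(4-methoxyphenyl)methoxy]methyl}but-3-en-1-yl]-5-[(1E)-2-{[(tert-butyldimethylsilyl)oxy]methyl}hexa-1,5-dien-1-yl]-3-methylideneoxolan-2-one; 30 (2S)-2-methylbutanoic acid
Product: 31 (1R,2S)-2-[(tert-butyldimethylsilyl)oxy]-1-[(2R,3S)-2-[(1E)-2-{[(tert-butyldimethylsilyl)oxy]methyl}hexa-1,5-dien-1-yl]-4-methylidene-5-oxooxolan-3-yl]-3-{[(4-methoxyphenyl)methoxy]methyl}but-3-en-1-yl (2S)-2-methylbutanoate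
Conditions: DCC, DMAP (cat.), CH2Cl2, 0 °C → rt
Reagents that add atoms: none
Why: Steglich esterification acylates the C8 hydroxyl with retention, and the mild carbodiimide/DMAP conditions preserve the α-stereocentre of the acid.

Step 20
Reactants: 31 (1R,2S)-2-[(tert-butyldimethylsilyl)oxy]-1-[(2R,3S)-2-[(1E)-2-{[(tert-butyldimethylsilyl)oxy]methyl}hexa-1,5-dien-1-yl]-4-methylidene-5-oxooxolan-3-yl]-3-{[(4-methoxyphenyl)methoxy]methyl}but-3-en-1-yl (2S)-2-methylbutanoate
Product: 32 (3aS,4R,5S,6Z,10E,11aR)-5-[(tert-butyldimethylsilyl)oxy]-10-{[(tert-butyldimethylsilyl)oxy]methyl}-6-{[(4-methoxyphenyl)methoxy]methyl}-3-methylidene-2-oxo-2,3,3a,4,5,8,9,11a-octahydrocyclodeca[b]furan-4-yl (2S)-2-methylbutanoate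
Conditions: second-generation Hoveyda–Grubbs catalyst (15–20 mol %), toluene (1 mM), 90 °C, argon sparge
Reagents that add atoms: none
Why: Ring-closing metathesis: the ruthenium carbene forms at the unhindered terminal alkene and closes onto the 1,1-disubstituted C10 alkene with loss of ethene; closure onto the α-methylene lactone would need a bridgehead alkene, and the ten-membered ring that already holds a cis alkene and a trans-fused lactone is expected to accept only the ring-cis C1=C10 geometry.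

Step 21
Reactants: 32 (3aS,4R,5S,6Z,10E,11aR)-5-[(tert-butyldimethylsilyl)oxy]-10-{[(tert-butyldimethylsilyl)oxy]methyl}-6-{[(4-methoxyphenyl)methoxy]methyl}-3-methylidene-2-oxo-2,3,3a,4,5,8,9,11a-octahydrocyclodeca[b]furan-4-yl (2S)-2-methylbutanoate
Product: 33 (3aS,4R,5S,6Z,10E,11aR)-5-[(tert-butyldimethylsilyl)oxy]-10-{[(tert-butyldimethylsilyl)oxy]methyl}-6-(hydroxymethyl)-3-methylidene-2-oxo-2,3,3a,4,5,8,9,11a-octahydrocyclodeca[b]furan-4-yl (2S)-2-methylbutanoate
Conditions: DDQ, CH2Cl2/pH 7 buffer, 0 °C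
Reagents that add atoms: none
Why: Oxidative PMB cleavage frees only the C14 hydroxyl, since the silyl ethers, the ester and the α-methylene lactone are inert to DDQ.

Step 22
Reactants: 33 (3aS,4R,5S,6Z,10E,11aR)-5-[(tert-butyldimethylsilyl)oxy]-10-{[(tert-butyldimethylsilyl)oxy]methyl}-6-(hydroxymethyl)-3-methylidene-2-oxo-2,3,3a,4,5,8,9,11a-octahydrocyclodeca[b]furan-4-yl (2S)-2-methylbutanoate
Product: 34 (3aS,4R,5S,6E,10E,11aR)-5-[(tert-butyldimethylsilyl)oxy]-10-{[(tert-butyldimethylsilyl)oxy]methyl}-6-formyl-3-methylidene-2-oxo-2,3,3a,4,5,8,9,11a-octahydrocyclodeca[b]furan-4-yl (2S)-2-methylbutanoate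
Conditions: MnO2, CH2Cl2, rt
Reagents that add atoms: none
Why: Allylic oxidation of the only free hydroxyl gives the enal, whose geometry is fixed by the ring.

Step 23
Reactants: 34 (3aS,4R,5S,6E,10E,11aR)-5-[(tert-butyldimethylsilyl)oxy]-10-{[(tert-butyldimethylsilyl)oxy]methyl}-6-formyl-3-methylidene-2-oxo-2,3,3a,4,5,8,9,11a-octahydrocyclodeca[b]furan-4-yl (2S)-2-methylbutanoate
Product: 35 (3aS,4R,5S,6E,10E,11aR)-6-formyl-5-hydroxy-10-(hydroxymethyl)-3-methylidene-2-oxo-2,3,3a,4,5,8,9,11a-octahydrocyclodeca[b]furan-4-yl (2S)-2-methylbutanoate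
Conditions: HF·pyridine, pyridine/THF, 0 °C → rt
Reagents that add atoms: none
Why: Fluoride-mediated desilylation of both TBS ethers under buffered, mildly acidic conditions avoids C8→C9 acyl migration and conjugate addition to the enal or the methylene lactone.

## Compound list

1 | but-2-yne-1,4-diol | OCC#CCO | starting material
2 | 4-[(tert-butyldimethylsilyl)oxy]but-2-yn-1-ol | OCC#CCO[Si](C)(C)C(C)(C)C | intermediate
3 | cyclic vinylalanate: sodium 3-{[(tert-butyldimethylsilyl)oxy]methyl}-2,2-bis(2-methoxyethoxy)-2,5-dihydro-1,2-oxaaluminol-2-uide | [Na+].COCCO[Al-]1(OCCOC)OCC=C1CO[Si](C)(C)C(C)(C)C | intermediate (not isolated)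
4 | (2Z)-4-[(tert-butyldimethylsilyl)oxy]-3-iodobut-2-en-1-ol | OC/C=C(/CO[Si](C)(C)C(C)(C)C)I | intermediate
5 | but-3-en-1-ylzinc bromide (0.5 M in THF) | C=CCC[Zn]Br | starting material
6 | (2E)-3-{[(tert-butyldimethylsilyl)oxy]methyl}hepta-2,6-dien-1-ol | OC/C=C(/CO[Si](C)(C)C(C)(C)C)CCC=C | intermediate
7 | (2E)-3-{[(tert-butyldimethylsilyl)oxy]methyl}hepta-2,6-dienal | O=C/C=C(/CO[Si](C)(C)C(C)(C)C)CCC=C | intermediate
8 | 3-bromoprop-1-yne | C#CCBr | starting material
9 | 4-methoxybenzyl alcohol | COc1ccc(CO)cc1 | starting material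
10 | 1-methoxy-4-[(prop-2-yn-1-yloxy)methyl]benzene | C#CCOCc1ccc(OC)cc1 | intermediate
11 | alkynyl(methyl)zinc: methyl{3-[(4-methoxyphenyl)methoxy]prop-1-yn-1-yl}zinc | C[Zn]C#CCOCc1ccc(OC)cc1 | intermediate (not isolated)
12 | (4R,5E)-6-{[(tert-butyldimethylsilyl)oxy]methyl}-1-[(4-methoxyphenyl)methoxy]deca-5,9-dien-2-yn-4-ol | O[C@@H](C#CCOCc1ccc(OC)cc1)/C=C(/CO[Si](C)(C)C(C)(C)C)CCC=C | intermediate
13 | cyclic vinylalanate of 12: sodium 2,2-bis(2-methoxyethoxy)-1,2-oxaaluminol-2-uide carrying the (R)-configured C5 dienyl group and the 3-(PMB-oxymethyl) group | [Na+].COCCO[Al-]1(OCCOC)O[C@H](/C=C(/CO[Si](C)(C)C(C)(C)C)CCC=C)C=C1COCc1ccc(OC)cc1 | intermediate (not isolated)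
14 | (2Z,4R,5E)-6-{[(tert-butyldimethylsilyl)oxy]methyl}-2-iodo-1-[(4-methoxyphenyl)methoxy]deca-2,5,9-trien-4-ol | O[C@@H](/C=C(\I)COCc1ccc(OC)cc1)/C=C(/CO[Si](C)(C)C(C)(C)C)CCC=C | intermediate
15 | (5R)-5-[(1E)-2-{[(tert-butyldimethylsilyl)oxy]methyl}hexa-1,5-dien-1-yl]-3-{[(4-methoxyphenyl)methoxy]methyl}furan-2(5H)-one | O=C1O[C@H](/C=C(/CO[Si](C)(C)C(C)(C)C)CCC=C)C=C1COCc1ccc(OC)cc1 | intermediate
16 | (5R)-5-[(1E)-2-{[(tert-butyldimethylsilyl)oxy]methyl}hexa-1,5-dien-1-yl]-3-(hydroxymethyl)furan-2(5H)-one | O=C1O[C@H](/C=C(/CO[Si](C)(C)C(C)(C)C)CCC=C)C=C1CO | intermediate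
17 | (5R)-3-(bromomethyl)-5-[(1E)-2-{[(tert-butyldimethylsilyl)oxy]methyl}hexa-1,5-dien-1-yl]furan-2(5H)-one | O=C1O[C@H](/C=C(/CO[Si](C)(C)C(C)(C)C)CCC=C)C=C1CBr | intermediate
18 | 2,3-dibromoprop-1-ene | C=C(Br)CBr | starting material
19 | 1-{[(2-bromoprop-2-en-1-yl)oxy]methyl}-4-methoxybenzene | C=C(Br)COCc1ccc(OC)cc1 | intermediate
20 | methyl (4R)-2,2-dimethyl-1,3-dioxolane-4-carboxylate | COC(=O)[C@H]1COC(C)(C)O1 | starting material
21 | (4R)-N-methoxy-N,2,2-trimethyl-1,3-dioxolane-4-carboxamide | CON(C)C(=O)[C@H]1COC(C)(C)O1 | intermediate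
22 | 2-lithioallyl ether: {3-[(4-methoxyphenyl)methoxy]prop-1-en-2-yl}lithium | [Li]C(=C)COCc1ccc(OC)cc1 | intermediate (not isolated)
23 | 1-[(4R)-2,2-dimethyl-1,3-dioxolan-4-yl]-2-{[(4-methoxyphenyl)methoxy]methyl}prop-2-en-1-one | C=C(COCc1ccc(OC)cc1)C(=O)[C@H]1COC(C)(C)O1 | intermediate
24 | (1S)-1-[(4R)-2,2-dimethyl-1,3-dioxolan-4-yl]-2-{[(4-methoxyphenyl)methoxy]methyl}prop-2-en-1-ol | C=C(COCc1ccc(OC)cc1)[C@H](O)[C@H]1COC(C)(C)O1 | intermediate
25 | tert-butyl{[(1S)-1-[(4R)-2,2-dimethyl-1,3-dioxolan-4-yl]-2-{[(4-methoxyphenyl)methoxy]methyl}prop-2-en-1-yl]oxy}dimethylsilane | C=C(COCc1ccc(OC)cc1)[C@H](O[Si](C)(C)C(C)(C)C)[C@H]1COC(C)(C)O1 | intermediate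
26 | (2R,3S)-3-[(tert-butyldimethylsilyl)oxy]-4-{[(4-methoxyphenyl)methoxy]methyl}pent-4-ene-1,2-diol | C=C(COCc1ccc(OC)cc1)[C@H](O[Si](C)(C)C(C)(C)C)[C@H](O)CO | intermediate
27 | (2S)-2-[(tert-butyldimethylsilyl)oxy]-3-{[(4-methoxyphenyl)methoxy]methyl}but-3-enal | C=C(COCc1ccc(OC)cc1)[C@H](O[Si](C)(C)C(C)(C)C)C=O | intermediate
28 | allylzinc bromide: bromo{[(5R)-5-[(1E)-2-{[(tert-butyldimethylsilyl)oxy]methyl}hexa-1,5-dien-1-yl]-2-oxo-2,5-dihydrofuran-3-yl]methyl}zinc | O=C1O[C@H](/C=C(/CO[Si](C)(C)C(C)(C)C)CCC=C)C=C1C[Zn]Br | intermediate (not isolated)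
29 | (4R,5R)-4-[(1R,2S)-2-[(tert-butyldimethylsilyl)oxy]-1-hydroxy-3-{[(4-methoxyphenyl)methoxy]methyl}but-3-en-1-yl]-5-[(1E)-2-{[(tert-butyldimethylsilyl)oxy]methyl}hexa-1,5-dien-1-yl]-3-methylideneoxolan-2-one | C=C1C(=O)O[C@H](/C=C(/CO[Si](C)(C)C(C)(C)C)CCC=C)[C@H]1[C@@H](O)[C@@H](O[Si](C)(C)C(C)(C)C)C(=C)COCc1ccc(OC)cc1 | intermediate
30 | (2S)-2-methylbutanoic acid | CC[C@H](C)C(=O)O | starting material
31 | (1R,2S)-2-[(tert-butyldimethylsilyl)oxy]-1-[(2R,3S)-2-[(1E)-2-{[(tert-butyldimethylsilyl)oxy]methyl}hexa-1,5-dien-1-yl]-4-methylidene-5-oxooxolan-3-yl]-3-{[(4-methoxyphenyl)methoxy]methyl}but-3-en-1-yl (2S)-2-methylbutanoate | C=C1C(=O)O[C@H](/C=C(/CO[Si](C)(C)C(C)(C)C)CCC=C)[C@H]1[C@@H](OC(=O)[C@@H](C)CC)[C@@H](O[Si](C)(C)C(C)(C)C)C(=C)COCc1ccc(OC)cc1 | intermediate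
32 | (3aS,4R,5S,6Z,10E,11aR)-5-[(tert-butyldimethylsilyl)oxy]-10-{[(tert-butyldimethylsilyl)oxy]methyl}-6-{[(4-methoxyphenyl)methoxy]methyl}-3-methylidene-2-oxo-2,3,3a,4,5,8,9,11a-octahydrocyclodeca[b]furan-4-yl (2S)-2-methylbutanoate | C=C1C(=O)O[C@@H]2/C=C(/CO[Si](C)(C)C(C)(C)C)CC/C=C(/COCc3ccc(OC)cc3)[C@H](O[Si](C)(C)C(C)(C)C)[C@H](OC(=O)[C@@H](C)CC)[C@@H]12 | intermediate
33 | (3aS,4R,5S,6Z,10E,11aR)-5-[(tert-butyldimethylsilyl)oxy]-10-{[(tert-butyldimethylsilyl)oxy]methyl}-6-(hydroxymethyl)-3-methylidene-2-oxo-2,3,3a,4,5,8,9,11a-octahydrocyclodeca[b]furan-4-yl (2S)-2-methylbutanoate | C=C1C(=O)O[C@@H]2/C=C(/CO[Si](C)(C)C(C)(C)C)CC/C=C(/CO)[C@H](O[Si](C)(C)C(C)(C)C)[C@H](OC(=O)[C@@H](C)CC)[C@@H]12 | intermediate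
34 | (3aS,4R,5S,6E,10E,11aR)-5-[(tert-butyldimethylsilyl)oxy]-10-{[(tert-butyldimethylsilyl)oxy]methyl}-6-formyl-3-methylidene-2-oxo-2,3,3a,4,5,8,9,11a-octahydrocyclodeca[b]furan-4-yl (2S)-2-methylbutanoate | C=C1C(=O)O[C@@H]2/C=C(/CO[Si](C)(C)C(C)(C)C)CC/C=C(/C=O)[C@H](O[Si](C)(C)C(C)(C)C)[C@H](OC(=O)[C@@H](C)CC)[C@@H]12 | intermediate
35 | (3aS,4R,5S,6E,10E,11aR)-6-formyl-5-hydroxy-10-(hydroxymethyl)-3-methylidene-2-oxo-2,3,3a,4,5,8,9,11a-octahydrocyclodeca[b]furan-4-yl (2S)-2-methylbutanoate (CNP0331447.11) | C=C1C(=O)O[C@@H]2/C=C(/CO)CC/C=C(/C=O)[C@H](O)[C@H](OC(=O)[C@@H](C)CC)[C@@H]12 | target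

## Step count and risks

Total step count: 23.
Longest linear sequence: 15 steps (steps 1–4, 6–10 and 18–23, from 1 to 35), which is 0.65 of the total. The fragment 2 branch (steps 11–17) and steps 5 and 12 lie outside it.

The three steps most likely to fail:

Step 20 (ring-closing metathesis of 31). A trisubstituted alkene must form in a ten-membered ring from a 1,1-disubstituted alkene flanked by a silyloxy-bearing carbon and a PMB-oxymethyl group, so oligomerisation or no reaction is possible. The fallback sets out from 31 and comes back at 33. The PMB ether is removed first with DDQ to give des-PMB seco ester F1. Its free allylic hydroxyl next to the 1,1-disubstituted alkene lowers the steric demand and is known to accelerate metathesis at such an alkene. Ring closure of F1 with the same ruthenium catalyst at high dilution then gives 33 directly, so deprotection precedes cyclisation and the metathesis substrate is a different one.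

Step 18 (Barbier union of 17 and 27). The aldehyde is an epimerisable α-silyloxy β,γ-unsaturated aldehyde, and the facial preferences of the lactone and of the aldehyde must reinforce each other. If they do not, the main product will carry the opposite configuration at C8. The fallback sets out from 17 and 27 and comes back at 31. Should the coupling give mainly C8-epimeric coupling product F2, it is esterified with inversion instead of retention: a Mitsunobu reaction of F2 with acid 30 (PPh3, diisopropyl azodicarboxylate, toluene, 0 °C → rt) delivers 31.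

Step 6 (asymmetric alkynylation of 7 with 10). The β,β-disubstituted enal is a less reactive and less selective substrate than simple enals, and the facial sense rests on the stated assumption. The fallback sets out from 7 and 10 and comes back at 12. The lithium acetylide of 10 (n-BuLi, THF, −78 °C) is added to 7 to give racemic propargylic alcohol F3. Oxidation with MnO2 gives ynone F4. Enantioselective reduction with the (R)-2-methyl-CBS-oxazaborolidine and BH3·SMe2 (alkynyl as the small group, alkenyl as the large group) then gives (R)-12, so C6 is set by asymmetric reduction instead of asymmetric addition.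

## Further compounds

F1 | step 20 | des-PMB seco ester, (1R,2S)-2-[(tert-butyldimethylsilyl)oxy]-1-[(2R,3S)-2-[(1E)-2-{[(tert-butyldimethylsilyl)oxy]methyl}hexa-1,5-dien-1-yl]-4-methylidene-5-oxooxolan-3-yl]-3-(hydroxymethyl)but-3-en-1-yl (2S)-2-methylbutanoate | C=C1C(=O)O[C@H](/C=C(/CO[Si](C)(C)C(C)(C)C)CCC=C)[C@H]1[C@@H](OC(=O)[C@@H](C)CC)[C@@H](O[Si](C)(C)C(C)(C)C)C(=C)CO
F2 | step 18 | C8-epimeric coupling product, (4R,5R)-4-[(1S,2S)-2-[(tert-butyldimethylsilyl)oxy]-1-hydroxy-3-{[(4-methoxyphenyl)methoxy]methyl}but-3-en-1-yl]-5-[(1E)-2-{[(tert-butyldimethylsilyl)oxy]methyl}hexa-1,5-dien-1-yl]-3-methylideneoxolan-2-one | C=C1C(=O)O[C@H](/C=C(/CO[Si](C)(C)C(C)(C)C)CCC=C)[C@H]1[C@H](O)[C@@H](O[Si](C)(C)C(C)(C)C)C(=C)COCc1ccc(OC)cc1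
F3 | step 6 | racemic propargylic alcohol, (4RS,5E)-6-{[(tert-butyldimethylsilyl)oxy]methyl}-1-[(4-methoxyphenyl)methoxy]deca-5,9-dien-2-yn-4-ol | OC(C#CCOCc1ccc(OC)cc1)/C=C(/CO[Si](C)(C)C(C)(C)C)CCC=C
F4 | step 6 | ynone, (5E)-6-{[(tert-butyldimethylsilyl)oxy]methyl}-1-[(4-methoxyphenyl)methoxy]deca-5,9-dien-2-yn-4-one | O=C(C#CCOCc1ccc(OC)cc1)/C=C(/CO[Si](C)(C)C(C)(C)C)CCC=C
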